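I decided to follow alder by its rate and to leave its concentrations aside.

| flask | starting complex | incoming ligand | leaving ligand | remark | time |
|---|---|---|---|---|---|
| dusk | 0.50 M | 0.24 M | 1 M | run made earlier |  |
| winter | 0.50 M | 0.57 M | 1 M | run made earlier |  |
| autumn | 0.50 M | 1.7 M | 1 M | run made earlier |  |
| alder | 0.50 M | 0.250 M | 1.00 M |  | 20 min |
| elm | 0.50 M | 1.00 M | 1.00 M |  | 20 min |
| ash | 0.50 M | 1.50 M | 1.00 M |  | 20 min |

| run | time / min | complex with two exchanged / % | starting complex / % |
|---|---|---|---|
| dusk | 3.00 | 4.8 | 75.7 |
| dusk | 6.00 | 7.7 | 69.0 |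
| dusk | 8.00 | 6.2 | 64.9 |
| dusk | 12.0 | 7.3 | 62.5 |
| dusk | 15.0 | 7.2 | 60.7 |
| winter | 1.00 | 3.0 | 76.3 |
| winter | 2.00 | 11.2 | 63.4 |
| winter | 4.00 | 25.1 | 50.8 |
| winter | 8.00 | 34.6 | 39.7 |
| winter | 15.0 | 38.3 | 34.8 |
| autumn | 1.00 | 27.2 | 46.5 |
| autumn | 2.00 | 54.0 | 26.1 |
| autumn | 4.00 | 78.9 | 14.1 |
| autumn | 8.00 | 92.5 | 3.8 |
| autumn | 15.0 | 96.5 | 0.6 |

(scatter of a reading: 1 percentage point)
- a reading or a percentage of complex with two exchanged counts all its forms, free or not
- a reading of starting complex is of its free form alone
* amount of complex with two exchanged at the end, in percent of the starting complex charged, for each flask in turn (alder, elm, ash)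

1. I replaced the falling [incoming ligand] by its mean over a short interval, counting one ligand per starting complex lost and one more per complex with two exchanged. The first reading of the autumn run gave 0.511 M⁻¹ min⁻¹. This is the first-exchange constant: the logarithm of the fall in starting complex, per minute and per molar of mean ligand. The winter run's second reading gave 0.506 M⁻¹ min⁻¹, so the mean cost little there.

2. Alder's first step should start at 0.0639 M min⁻¹.

3. I read two slowing factors from the dusk run. The dusk run, charged almost alike, kept 60.7% of its starting complex at 15.0 min, a factor 0.607. The same uptake of ligand would leave alder a factor 0.0700 of its ligand, a loose reading, given the scatter.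

4. Together these leave 0.0425 of the starting forward rate. Incoming ligand is the limiting reagent in alder, so I committed to about dusk's last reading, 7.2%.

5. The forecast gave 8%, 72% and 94% for alder, elm and ash, its alder figure higher than mine: “I therefore lean on interpolation.”

6. The flasks gave 6.81%, 80.3% and 95.5%, in the same order.

    starting complex + incoming ligand ⇌ leaving ligand + complex with one exchanged (K = 110, k = 0.00820 M⁻¹ s⁻¹)
    complex with one exchanged + incoming ligand ⇌ leaving ligand + complex with two exchanged (K = 5.10, k = 0.0180 M⁻¹ s⁻¹)
    complex with two exchanged + incoming ligand ⇌ leaving ligand + complex with three exchanged (K = 2.60, k = 7.70 × 10⁻⁴ M⁻¹ s⁻¹)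
    starting complex + complex with two exchanged ⇌ idle adduct, settled at all times (K = 1.20 M⁻¹)
    crystals ⇌ complex with two exchanged, rate k5*(cs5 - [complex with two exchanged]) while solid is left; crystals form when [complex with two exchanged] > cs5 (solubility = 15.0 mM, k = 0.250 s⁻¹)
    complex with two exchanged → over-reaction product (k = 1.00 × 10⁻⁴ s⁻¹)

7. At the end of alder the second step relaxed with a half-life of 1.52 min, shorter than the first step's 4.33 min and short against 20 min. Alder then held 32.3% complex with one exchanged beside 6.81% with two. From alder's end contents, 0.511 M⁻¹ min⁻¹ puts the first step's forward use of ligand at 0.870 of the second's, and alder's forward ratio was 0.84. Carried to elm with mean ligand from 10.0 min to 20.0 min, the forward step alone reckons starting complex down from 13.7% to 5.86%; elm held 7.12% unbound.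

(The runs stem from a simulated flask for substances that don't exist; scatter was added.)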